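**Assumption:** (2S)-naringenin is bought as the single enantiomer (citrus-derived, ≥98% ee, checked by chiral HPLC on receipt). Flavanone numbering is used throughout (ring A = C5–C8, ring B = primed positions).

## Retrosynthetic overview

1. Target ⇒ cleave a 7-O-pivalate; disconnect C5'–dienyl to aryl iodide + 2-methylbut-1-en-3-yne (Ni-electrocatalytic reductive hydroarylation, new).
2. Disconnect C3'–prenyl to a symmetric 3',5'-diiodide + prenyl acetate (Ni-electroreductive cross-electrophile coupling, desymmetrising mono-coupling).
3. The 3',5'-diiodo-4'-methoxy ring B comes from phenol-directed diiodination and O-methylation of 7-O-pivaloyl-(2S)-naringenin.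
4. No ring is formed: rings A, C and B and the C2 stereocentre are bought intact in (2S)-naringenin. Every step is base-free or only weakly basic, so C2 cannot epimerise through the chalcone.

## Route

**Step 1**
Reactants: 1, (2S)-naringenin; 2, pivaloyl chloride
Product: 3, (2S)-7-O-pivaloylnaringenin [(2S)-5-hydroxy-2-(4-hydroxyphenyl)-4-oxochroman-7-yl pivalate]
Conditions: PivCl (1.05 equiv), i-Pr2NEt (1.1 equiv), THF, −20 → 0 °C
Reagents that add atoms: pivaloyl chloride, CC(C)(C)C(=O)Cl
Why: Chemoselective phenol O-acylation: one equivalent of Hünig's base ionises only the 7-OH (vinylogous acid, pKa ≈ 7.5), while the 5-OH is locked in the chelate with C4=O and the 4'-OH (pKa ≈ 10) stays protonated; C2 is untouched in this cold, weakly basic medium.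

**Step 2**
Reactants: 3; 4, benzyltrimethylammonium dichloroiodate
Product: 5, (2S)-3',5'-diiodo-7-O-pivaloylnaringenin [(2S)-5-hydroxy-2-(4-hydroxy-3,5-diiodophenyl)-4-oxochroman-7-yl pivalate]
Conditions: BnMe3N·ICl2 (2.1 equiv), NaHCO3 (4 equiv), CH2Cl2–MeOH 5:2, 0 °C → rt, dark
Reagents that add atoms: benzyltrimethylammonium dichloroiodate, C[N+](C)(C)Cc1ccccc1.Cl[I-]Cl
Why: Electrophilic aromatic iodination of a free para-substituted phenol takes both ortho positions (as in tyrosine diiodination); ring B carries the only free, ionisable OH, whereas ring A is damped by the 7-pivalate and its chelated 5-OH; no stereocentre is made and solid bicarbonate at rt should be too weak to open the pyranone.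

**Step 3**
Reactants: 5; 6, methanol
Product: 7, (2S)-3',5'-diiodo-4'-O-methyl-7-O-pivaloylnaringenin [(2S)-5-hydroxy-2-(3,5-diiodo-4-methoxyphenyl)-4-oxochroman-7-yl pivalate]
Conditions: MeOH (1.5 equiv), PPh3 (1.3 equiv), DIAD (1.3 equiv), THF, 0 °C → rt
Reagents that add atoms: methanol, CO
Why: Mitsunobu etherification under neutral conditions methylates the 2,6-diiodophenol (pKa ≈ 6.5, the only acidic non-chelated OH) and leaves the H-bonded 5-OH alone; with no free base present C2 is not at risk, and the 4'-OMe then blocks the quinone-methide epimerisation pathway for the rest of the route.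

**Step 4**
Reactants: 7; 8, prenyl acetate (3-methylbut-2-en-1-yl acetate)
Product: 9, (2S)-5-hydroxy-2-[3-iodo-4-methoxy-5-(3-methylbut-2-en-1-yl)phenyl]-4-oxochroman-7-yl pivalate
Conditions: NiBr2·dme (10 mol%), 2,2'-bipyridine (10 mol%), 8 (1.05 equiv), n-Bu4NBr (0.1 M), DMF, undivided cell, Zn anode/Ni-foam cathode, 5 mA constant current, 2.1 F mol⁻¹, rt
Reagents that add atoms: prenyl acetate, CC(C)=CCOC(C)=O
Why: Nickel-catalysed electroreductive cross-electrophile coupling of an aryl iodide with an allylic acetate (sacrificial-anode process): cathodic (bpy)Ni(0) inserts into C–I, the aryl–Ni captures prenyl acetate as a π-(1,1-dimethylallyl) complex and reductive elimination at the unhindered CH2 terminus gives the linear prenyl arene; replacing an electron-withdrawing meta-iodine by an alkyl group makes 9 slower in oxidative addition than 7, so mono-coupling dominates at 2.1 F mol⁻¹, and the base-free rt medium leaves C2 untouched.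

**Step 5**
Reactants: 9; 10, 2-methylbut-1-en-3-yne
Product: 11, (2S)-5-hydroxy-2-{4-methoxy-3-[(1E)-3-methylbuta-1,3-dien-1-yl]-5-(3-methylbut-2-en-1-yl)phenyl}-4-oxochroman-7-yl pivalate
Conditions: NiBr2·dme (10 mol%), dtbbpy (12 mol%), 10 (3 equiv), H2O (5 equiv), n-Bu4NBF4 (0.1 M), DMA, sealed undivided cell, Zn anode/RVC cathode, 4 mA, 2.2 F mol⁻¹, 5–10 °C
Reagents that add atoms: 2-methylbut-1-en-3-yne, C=C(C)C#C (water supplies only H)
Why: Proposed new method: Ni-electrocatalytic anti-Markovnikov reductive hydroarylation of a terminal 1,3-enyne — cathodic (dtbbpy)Ni(0) adds Ar–I, syn-arylnickelation of the alkyne puts the aryl on the unhindered CH terminus and Ni on the carbon bearing the isopropenyl group (η3-butadienyl stabilised), and after one-electron reduction the dienyl–Ni bond is protonated by water with retention, so Ar and the new H are cis and only the (E)-1-aryl-3-methylbuta-1,3-diene forms; the closest known reaction types are Pd/formate reductive-Heck hydroarylation of alkynes and the Ni-electroreductive aryl halide coupling of step 4; with no base and no light, neither C2 nor the E-diene is scrambled.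

**Step 6**
Reactants: 11
Product: 12, target, (2S)-5,7-dihydroxy-2-{4-methoxy-3-[(1E)-3-methylbuta-1,3-dien-1-yl]-5-(3-methylbut-2-en-1-yl)phenyl}chroman-4-one
Conditions: NH3 (7 M in MeOH), 0 °C → rt
Reagents that add atoms: none
Why: Aminolysis of an activated aryl ester (the leaving group is the pKa ≈ 7.5 7-phenoxide) is fast under conditions too weakly basic for retro-oxa-Michael opening at C2 and inert toward the prenyl and diene groups.

## Compound list

1 | (2S)-naringenin | Oc1ccc(cc1)[C@@H]1CC(=O)c2c(O)cc(O)cc2O1 | starting material
2 | pivaloyl chloride | CC(C)(C)C(=O)Cl | starting material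
3 | (2S)-7-O-pivaloylnaringenin | Oc1ccc(cc1)[C@@H]1CC(=O)c2c(O)cc(OC(=O)C(C)(C)C)cc2O1 | intermediate
4 | benzyltrimethylammonium dichloroiodate | C[N+](C)(C)Cc1ccccc1.Cl[I-]Cl | starting material
5 | (2S)-3',5'-diiodo-7-O-pivaloylnaringenin | Oc1c(I)cc(cc1I)[C@@H]1CC(=O)c2c(O)cc(OC(=O)C(C)(C)C)cc2O1 | intermediate
6 | methanol | CO | starting material
7 | (2S)-3',5'-diiodo-4'-O-methyl-7-O-pivaloylnaringenin | COc1c(I)cc(cc1I)[C@@H]1CC(=O)c2c(O)cc(OC(=O)C(C)(C)C)cc2O1 | intermediate
8 | prenyl acetate | CC(C)=CCOC(C)=O | starting material
9 | (2S)-3'-iodo-4'-methoxy-5'-prenyl-7-O-pivaloyl flavanone | COc1c(I)cc(cc1CC=C(C)C)[C@@H]1CC(=O)c2c(O)cc(OC(=O)C(C)(C)C)cc2O1 | intermediate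
10 | 2-methylbut-1-en-3-yne | C=C(C)C#C | starting material
11 | 7-O-pivalate of the target | COc1c(/C=C/C(C)=C)cc(cc1CC=C(C)C)[C@@H]1CC(=O)c2c(O)cc(OC(=O)C(C)(C)C)cc2O1 | intermediate
12 | (2S)-5,7-dihydroxy-2-{4-methoxy-3-[(1E)-3-methylbuta-1,3-dien-1-yl]-5-(3-methylbut-2-en-1-yl)phenyl}chroman-4-one | C=C(C)/C=C/c1cc([C@@H]2CC(=O)c3c(O)cc(O)cc3O2)cc(CC=C(C)C)c1OC | target

## Summary

Total steps: 6. Longest linear sequence: 6.

Steps most likely to fail, each with one fallback:

1. **Step 5 (proposed new electroreductive enyne hydroarylation).** Risks are Ni-mediated alkyne oligomerisation, Sonogashira-type alkynylation, hydrodeiodination, and allene or over-reduced by-products. Fallback (known chemistry): neutral Stille coupling of 9 with (E)-tributyl(3-methylbuta-1,3-dien-1-yl)stannane, made in one step by hydrostannation of 10 with Bu3SnH; conditions Pd2(dba)3/AsPh3/CuI, DMF, 45 °C; then step 6.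

2. **Step 4 (mono-selective electro-prenylation of the diiodide).** Risks are double prenylation, protodeiodination by the 5-OH, and biaryl formation. Fallback: give up desymmetrising a symmetric dihalide. Halogenate 3 stepwise (BnMe3N·Br3, 1.0 equiv, then BnMe3N·ICl2) to the 3'-bromo-5'-iodo phenol and methylate as in step 3. Then use a Pd-catalysed Stille prenylation with tributyl(prenyl)stannane, which distinguishes C–I from C–Br by oxidative-addition rate, and keep the bromide for the dienyl unit.

3. **Step 2 (ring-B-selective diiodination).** Risks are competing iodination at C6/C8 of ring A and partial C2 epimerisation through the 4'-phenoxide; check ee by chiral HPLC after this step. Fallback: iodinate exhaustively, then strip the ring-A iodines selectively by protodeiodination (aq. Na2SO3 or catalytic HI); C–I bonds on the phloroglucinol-type ring are far more labile than ortho-iodophenol C–I bonds. Then continue from 5.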